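**Retrosynthetic overview**

1. The target is reached by MOM removal from its bis-MOM ether. The furan ring is closed last, by intramolecular addition–elimination of the 2'-phenoxide at C2 of a 2-(methylsulfanyl)isoflavone. The pyranone (ring C) comes from a 2-hydroxydeoxybenzoin and CS2, and the deoxybenzoin from Pd-catalysed α-arylation of the ring A methyl ketone with the ring B bromochromene.
2. The ring B bromochromene comes from 2,5-dihydroxybenzaldehyde by Baeyer–Villiger oxidation, bromination and a propargyl ether Claisen cascade.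
3. The ring A ketone comes from directed ortho-lithiation/acetylation of a prenylated chromane made in the key step, a one-pot ring-closing metathesis/aromatic Claisen rearrangement of a mirror-symmetric 2-vinylphloroglucinol bis(1,1-dimethylallyl) ether. The metathesis closes the dihydropyran ring across its C3–C4 bond (formed as C3=C4, hydrogenated in the next step); the Claisen shift installs the C8 prenyl group and frees 7-OH.
4. Enabling feature: in ring A, C6 (which carries pyran C4) lies between O5 and O7. The O5–C(CH3)2–C3 arm of the dihydropyran and the 7-OH/8-prenyl pair are therefore the two fates (metathesis versus [3,3] shift) of identical O–C(CH3)2–CH=CH2 groups on either side of a C6 vinyl group, and no O5/O7 differentiation is needed.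
5. Ring order: dihydropyran on ring A (step 4), chromene pyran on ring B (step 13, separate branch), pyranone ring C (step 16), furan (step 17).

Key step: step 4

Remark: flavonoid numbering (O1, C2–C4, C4a–C8a, primed atoms for ring B) is used for the core and chromane/chromene numbering for the building blocks; the target has no stereocentre.

**Step 1**
Reactants: 1 2,4,6-trihydroxybenzaldehyde
Product: 2 2,6-dihydroxy-4-(methoxymethoxy)benzaldehyde
Conditions: MOMCl (1.0 equiv), i-Pr2NEt, CH2Cl2–THF, −20 → 0 °C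
Reagents that add atoms: chloromethyl methyl ether, COCCl
Why: Williamson-type MOM etherification should occur at the 4-OH, the only phenol not hydrogen-bonded to the formyl group and the most acidic one.

**Step 2**
Reactants: 2 2,6-dihydroxy-4-(methoxymethoxy)benzaldehyde
Product: 3 4-(methoxymethoxy)-2,6-bis[(2-methylbut-3-en-2-yl)oxy]benzaldehyde
Conditions: tert-butyl (2-methylbut-3-en-2-yl) carbonate (2.6 equiv), Pd(PPh3)4 (5 mol %), THF, 0 °C → rt
Reagents that add atoms: tert-butyl (2-methylbut-3-en-2-yl) carbonate, C=CC(C)(C)OC(=O)OC(C)(C)C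
Why: In this Tsuji–Trost O-allylation zerovalent palladium ionizes the tertiary carbonate to a 1,1-dimethyl-π-allyl complex, which the phenoxides (formed by the released tert-butoxide) should attack at the more substituted terminus under kinetic control to give both tertiary aryl ethers.

**Step 3**
Reactants: 3 4-(methoxymethoxy)-2,6-bis[(2-methylbut-3-en-2-yl)oxy]benzaldehyde
Product: 4 2-ethenyl-5-(methoxymethoxy)-1,3-bis[(2-methylbut-3-en-2-yl)oxy]benzene
Conditions: Ph3PCH3Br, KOt-Bu, THF, 0 °C
Reagents that add atoms: methyltriphenylphosphonium bromide (precursor of Ph3P=CH2), C[P+](c1ccccc1)(c1ccccc1)c1ccccc1.[Br-]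
Why: Wittig methylenation with the non-stabilized ylide should convert even this di-ortho-substituted aldehyde at 0 °C, far below the onset of Claisen rearrangement of the tertiary allyl ethers.

**Step 4**
Reactants: 4 2-ethenyl-5-(methoxymethoxy)-1,3-bis[(2-methylbut-3-en-2-yl)oxy]benzene
Product: 7 7-(methoxymethoxy)-2,2-dimethyl-6-(3-methylbut-2-en-1-yl)-2H-chromen-5-ol, via chromene allyl ether 5 (not isolated), via Claisen dienone 6 (not isolated)
Conditions: second-generation Grubbs catalyst RuCl2(=CHPh)(H2IMes)(PCy3) (5 mol %), PhMe (5 mM), 40 °C; then ethyl vinyl ether (catalyst quench), 120 °C (sealed)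
Reagents that add atoms: none
Why: The ruthenium alkylidene exchanges onto the aryl vinyl group and then undergoes intramolecular [2+2] cycloaddition/cycloreversion with the CH=CH2 terminus of one O–C(CH3)2–CH=CH2 arm, expelling ethene and joining the benzylic vinyl carbon (the later pyran C4) to the CH next to the quaternary carbon (the later C3); the closest precedent is the ring-closing metathesis of allyl 2-vinylaryl ethers to 2H-chromenes. The six-membered oxygen ring is thus closed by olefin metathesis across its C3–C4 bond (formed as C3=C4 and saturated in step 5), with the O–C2 bond already in place. Because 4 has a mirror plane through the vinyl group and the OMOM carbon, closure onto either arm gives the same chromene 5, so no selectivity between the arms is needed. On heating, the remaining arm of 5, a type 3 olefin that does not homodimerize, undergoes an aromatic Claisen [3,3]-sigmatropic shift to its only free ortho carbon to give dienone 6, whose enolization restores the arene, frees the phenol and leaves a prenyl group bound through CH2. No stereocentre survives, since the sp3 carbon of 6 is lost on tautomerization. The selectivities required are metathesis before rearrangement (40 °C against 120 °C), ring closure over cross-metathesis (5 mM dilution and the hindered quaternary allylic carbon) and ortho over para migration (a free ortho position next to the ether oxygen).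

**Step 5**
Reactants: 7 7-(methoxymethoxy)-2,2-dimethyl-6-(3-methylbut-2-en-1-yl)-2H-chromen-5-ol
Product: 8 7-(methoxymethoxy)-2,2-dimethyl-6-(3-methylbut-2-en-1-yl)chroman-5-ol
Conditions: H2 (1 atm), RhCl(PPh3)3 (5 mol %), PhH–EtOH, rt
Reagents that add atoms: none
Why: Homogeneous catalytic hydrogenation with RhCl(PPh3)3 is strongly sensitive to alkene substitution, so the cis-disubstituted C3=C4 bond should be saturated while the trisubstituted prenyl double bond is left, bringing the ring to the chromane level of the target.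

**Step 6**
Reactants: 8 7-(methoxymethoxy)-2,2-dimethyl-6-(3-methylbut-2-en-1-yl)chroman-5-ol
Product: 9 5,7-bis(methoxymethoxy)-2,2-dimethyl-6-(3-methylbut-2-en-1-yl)chromane
Conditions: MOMCl, i-Pr2NEt, CH2Cl2, 0 → 40 °C
Reagents that add atoms: chloromethyl methyl ether, COCCl
Why: Williamson-type MOM etherification masks the phenol (the later 7-OH) so that organolithium chemistry can follow and the ortho-prenylphenol stays protected to the end.

**Step 7**
Reactants: 9 5,7-bis(methoxymethoxy)-2,2-dimethyl-6-(3-methylbut-2-en-1-yl)chromane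
Product: 11 1-[5,7-bis(methoxymethoxy)-2,2-dimethyl-6-(3-methylbut-2-en-1-yl)chroman-8-yl]ethan-1-one, via aryllithium 10 (not isolated)
Conditions: n-BuLi, TMEDA, THF, −20 → 0 °C; MeC(O)N(OMe)Me, −78 → 0 °C; aq NH4Cl
Reagents that add atoms: N-methoxy-N-methylacetamide, CC(=O)N(C)OC; n-butyllithium, [Li]CCCC (lithium of intermediate 10 only)
Why: Directed ortho-metalation should take place at the only aromatic C–H, which lies between the OMOM group and the ring oxygen, and the Weinreb amide acylates the aryllithium without over-addition because its tetrahedral adduct is chelated.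

**Step 8**
Reactants: 12 2,5-dihydroxybenzaldehyde
Product: 13 2-hydroxy-5-[(triisopropylsilyl)oxy]benzaldehyde
Conditions: TIPSCl (1.05 equiv), imidazole, DMF, 0 °C
Reagents that add atoms: chlorotriisopropylsilane, CC(C)[Si](Cl)(C(C)C)C(C)C
Why: Silyl ether formation should be selective for the 5-OH, the phenol that is not hydrogen-bonded to the aldehyde.

**Step 9**
Reactants: 13 2-hydroxy-5-[(triisopropylsilyl)oxy]benzaldehyde
Product: 14 2-(methoxymethoxy)-5-[(triisopropylsilyl)oxy]benzaldehyde
Conditions: MOMCl, i-Pr2NEt, CH2Cl2, 0 → 40 °C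
Reagents that add atoms: chloromethyl methyl ether, COCCl
Why: Williamson-type MOM etherification of the remaining phenol gives the two ring B oxygens different protecting groups, which later lets the 2'-oxygen be freed alone.

**Step 10**
Reactants: 14 2-(methoxymethoxy)-5-[(triisopropylsilyl)oxy]benzaldehyde
Product: 16 2-(methoxymethoxy)-5-[(triisopropylsilyl)oxy]phenol, via aryl formate 15 (not isolated)
Conditions: mCPBA, CH2Cl2, 0 °C → rt; then Et3N (cat.), MeOH, 0 °C
Reagents that add atoms: 3-chloroperbenzoic acid, OOC(=O)c1cccc(Cl)c1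
Why: In this Baeyer–Villiger (Dakin-type) oxidation the electron-rich aryl group migrates to oxygen to give formate 15, which mild base-catalysed transesterification cleaves to the phenol.

**Step 11**
Reactants: 16 2-(methoxymethoxy)-5-[(triisopropylsilyl)oxy]phenol
Product: 17 4-bromo-2-(methoxymethoxy)-5-[(triisopropylsilyl)oxy]phenol
Conditions: NBS (1.0 equiv), CH2Cl2, −40 → 0 °C
Reagents that add atoms: N-bromosuccinimide, O=C1CCC(=O)N1Br
Why: Electrophilic aromatic bromination should go para to the free phenol (and ortho to the silyloxy group), the most activated position that is not flanked by two oxygen substituents.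

**Step 12**
Reactants: 17 4-bromo-2-(methoxymethoxy)-5-[(triisopropylsilyl)oxy]phenol
Product: 18 [2-bromo-5-(methoxymethoxy)-4-[(2-methylbut-3-yn-2-yl)oxy]phenoxy]tri(propan-2-yl)silane
Conditions: 3-chloro-3-methylbut-1-yne, CuCl2·2H2O (1 mol %), DBU, MeCN, 0 °C
Reagents that add atoms: 3-chloro-3-methylbut-1-yne, C#CC(C)(C)Cl
Why: Copper-catalysed propargylic substitution is the standard way to make tertiary aryl 1,1-dimethylpropargyl ethers from phenols under mild base.

**Step 13**
Reactants: 18 [2-bromo-5-(methoxymethoxy)-4-[(2-methylbut-3-yn-2-yl)oxy]phenoxy]tri(propan-2-yl)silane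
Product: 22 [(6-bromo-8-(methoxymethoxy)-2,2-dimethyl-2H-chromen-5-yl)oxy]tri(propan-2-yl)silane, via allenyl dienone 19 (not isolated), via allenylphenol 20 (not isolated), via quinone methide 21 (not isolated)
Conditions: o-xylene, 140 °C
Reagents that add atoms: none
Why: The thermal aryl propargyl ether cascade (aromatic Claisen rearrangement to the only free ortho carbon, enolization, [1,5]-hydrogen shift, oxa-6π electrocyclization) should give the 2,2-dimethyl-2H-chromene with the pyran fused at the C3'–O4' edge of ring B.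

**Step 14**
Reactants: 11 1-[5,7-bis(methoxymethoxy)-2,2-dimethyl-6-(3-methylbut-2-en-1-yl)chroman-8-yl]ethan-1-one; 22 [(6-bromo-8-(methoxymethoxy)-2,2-dimethyl-2H-chromen-5-yl)oxy]tri(propan-2-yl)silane
Product: 23 1-[5,7-bis(methoxymethoxy)-2,2-dimethyl-6-(3-methylbut-2-en-1-yl)chroman-8-yl]-2-{8-(methoxymethoxy)-2,2-dimethyl-5-[(triisopropylsilyl)oxy]-2H-chromen-6-yl}ethan-1-one
Conditions: Pd2(dba)3 (2.5 mol %), XPhos (6 mol %), NaOt-Bu (2.2 equiv), PhMe, 80 °C
Reagents that add atoms: none
Why: Palladium-catalysed α-arylation of a ketone enolate (Buchwald–Hartwig type) should join the unhindered methyl carbon of 11 to the aryl bromide, and mono-arylation is favoured because the product enolate is more hindered and more stabilized.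

**Step 15**
Reactants: 23 the deoxybenzoin of step 14
Product: 24 1-[7-hydroxy-5-(methoxymethoxy)-2,2-dimethyl-6-(3-methylbut-2-en-1-yl)chroman-8-yl]-2-{8-(methoxymethoxy)-2,2-dimethyl-5-[(triisopropylsilyl)oxy]-2H-chromen-6-yl}ethan-1-one
Conditions: MgBr2·OEt2, CH2Cl2–Et2O, 0 °C → rt; aq NH4Cl
Reagents that add atoms: none
Why: Chelation-controlled Lewis acid cleavage should remove only the MOM ether ortho to the ketone, because magnesium bridges the carbonyl and that acetal oxygen, leaving the two other MOM ethers and the silyl ether.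

**Step 16**
Reactants: 24 the 2-hydroxydeoxybenzoin of step 15
Product: 26 9-{8-(methoxymethoxy)-2,2-dimethyl-5-[(triisopropylsilyl)oxy]-2H-chromen-6-yl}-5-(methoxymethoxy)-2,2-dimethyl-8-(methylsulfanyl)-6-(3-methylbut-2-en-1-yl)-3,4-dihydro-2H,10H-pyrano[2,3-f]chromen-10-one (the 2-(methylsulfanyl)isoflavone), via chromene-2-thione 25 (not isolated)
Conditions: CS2, KOt-Bu, THF, 0 °C → rt; then MeI, 0 °C
Reagents that add atoms: carbon disulfide, S=C=S; iodomethane, CI
Why: Enolate addition to CS2, cyclization of the dithiocarboxylate onto the phenoxide with loss of hydrosulfide to thione 25 and S-methylation is the established deoxybenzoin-to-2-(alkylsulfanyl)isoflavone annulation, and it builds ring C with a leaving group at C2.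

**Step 17**
Reactants: 26 the 2-(methylsulfanyl)isoflavone of step 16
Product: 28 bis(methoxymethyl) ether of the target (7-O-MOM and 5'-O-MOM coumaronochromone), via phenol 27 (not isolated)
Conditions: Bu4NF, THF, 0 → 50 °C; aq NH4Cl
Reagents that add atoms: none
Why: Fluoride desilylation gives the 2'-phenoxide, which should close the furan ring by intramolecular addition–elimination (nucleophilic vinylic substitution) at C2 with loss of methanethiolate, so that no oxidant is needed in the presence of the electron-rich ring B.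

**Step 18**
Reactants: 28 bis(methoxymethyl) ether of the target
Product: 29 CNP0081330.0 (target)
Conditions: HCl (3 M aq), MeOH–THF, 40 °C
Reagents that add atoms: none
Why: Acid-catalysed acetal exchange (MOM cleavage) should free 7-OH and 5'-OH under conditions mild enough to leave the ortho-prenylphenol uncyclized and the chromene intact.

**Compound list**

1 | 2,4,6-trihydroxybenzaldehyde | O=Cc1c(O)cc(O)cc1O | starting material
2 | 2,6-dihydroxy-4-(methoxymethoxy)benzaldehyde | O=Cc1c(O)cc(OCOC)cc1O | intermediate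
3 | 4-(methoxymethoxy)-2,6-bis[(2-methylbut-3-en-2-yl)oxy]benzaldehyde | O=Cc1c(OC(C)(C)C=C)cc(OCOC)cc1OC(C)(C)C=C | intermediate
4 | 2-ethenyl-5-(methoxymethoxy)-1,3-bis[(2-methylbut-3-en-2-yl)oxy]benzene | C=Cc1c(OC(C)(C)C=C)cc(OCOC)cc1OC(C)(C)C=C | intermediate
5 | 7-(methoxymethoxy)-2,2-dimethyl-5-[(2-methylbut-3-en-2-yl)oxy]-2H-chromene | CC1(C)C=Cc2c(OC(C)(C)C=C)cc(OCOC)cc2O1 | intermediate
6 | 7-(methoxymethoxy)-2,2-dimethyl-6-(3-methylbut-2-en-1-yl)-2H-chromen-5(6H)-one (racemic Claisen dienone) | CC1(C)C=CC2=C(O1)C=C(OCOC)C(CC=C(C)C)C2=O | intermediate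
7 | 7-(methoxymethoxy)-2,2-dimethyl-6-(3-methylbut-2-en-1-yl)-2H-chromen-5-ol | CC1(C)C=Cc2c(O)c(CC=C(C)C)c(OCOC)cc2O1 | intermediate
8 | 7-(methoxymethoxy)-2,2-dimethyl-6-(3-methylbut-2-en-1-yl)chroman-5-ol | CC1(C)CCc2c(O)c(CC=C(C)C)c(OCOC)cc2O1 | intermediate
9 | 5,7-bis(methoxymethoxy)-2,2-dimethyl-6-(3-methylbut-2-en-1-yl)chromane | CC1(C)CCc2c(OCOC)c(CC=C(C)C)c(OCOC)cc2O1 | intermediate
10 | [5,7-bis(methoxymethoxy)-2,2-dimethyl-6-(3-methylbut-2-en-1-yl)chroman-8-yl]lithium | CC1(C)CCc2c(OCOC)c(CC=C(C)C)c(OCOC)c([Li])c2O1 | intermediate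
11 | 1-[5,7-bis(methoxymethoxy)-2,2-dimethyl-6-(3-methylbut-2-en-1-yl)chroman-8-yl]ethan-1-one | CC(=O)c1c(OCOC)c(CC=C(C)C)c(OCOC)c2c1OC(C)(C)CC2 | intermediate
12 | 2,5-dihydroxybenzaldehyde | O=Cc1cc(O)ccc1O | starting material
13 | 2-hydroxy-5-[(triisopropylsilyl)oxy]benzaldehyde | O=Cc1cc(O[Si](C(C)C)(C(C)C)C(C)C)ccc1O | intermediate
14 | 2-(methoxymethoxy)-5-[(triisopropylsilyl)oxy]benzaldehyde | O=Cc1cc(O[Si](C(C)C)(C(C)C)C(C)C)ccc1OCOC | intermediate
15 | 2-(methoxymethoxy)-5-[(triisopropylsilyl)oxy]phenyl formate | O=COc1cc(O[Si](C(C)C)(C(C)C)C(C)C)ccc1OCOC | intermediate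
16 | 2-(methoxymethoxy)-5-[(triisopropylsilyl)oxy]phenol | Oc1cc(O[Si](C(C)C)(C(C)C)C(C)C)ccc1OCOC | intermediate
17 | 4-bromo-2-(methoxymethoxy)-5-[(triisopropylsilyl)oxy]phenol | Oc1cc(O[Si](C(C)C)(C(C)C)C(C)C)c(Br)cc1OCOC | intermediate
18 | [2-bromo-5-(methoxymethoxy)-4-[(2-methylbut-3-yn-2-yl)oxy]phenoxy]tri(propan-2-yl)silane | C#CC(C)(C)Oc1cc(O[Si](C(C)C)(C(C)C)C(C)C)c(Br)cc1OCOC | intermediate
19 | 4-bromo-6-(methoxymethoxy)-2-(3-methylbuta-1,2-dien-1-yl)-3-[(triisopropylsilyl)oxy]cyclohexa-3,5-dien-1-one (racemic) | O=C1C(C=C=C(C)C)C(O[Si](C(C)C)(C(C)C)C(C)C)=C(Br)C=C1OCOC | intermediate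
20 | 4-bromo-6-(methoxymethoxy)-2-(3-methylbuta-1,2-dien-1-yl)-3-[(triisopropylsilyl)oxy]phenol | Oc1c(C=C=C(C)C)c(O[Si](C(C)C)(C(C)C)C(C)C)c(Br)cc1OCOC | intermediate
21 | 4-bromo-6-(methoxymethoxy)-2-(3-methylbut-2-en-1-ylidene)-3-[(triisopropylsilyl)oxy]cyclohexa-3,5-dien-1-one (ortho-quinone methide) | O=C1C(=CC=C(C)C)C(O[Si](C(C)C)(C(C)C)C(C)C)=C(Br)C=C1OCOC | intermediate
22 | [(6-bromo-8-(methoxymethoxy)-2,2-dimethyl-2H-chromen-5-yl)oxy]tri(propan-2-yl)silane | CC1(C)C=Cc2c(O1)c(OCOC)cc(Br)c2O[Si](C(C)C)(C(C)C)C(C)C | intermediate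
23 | 1-[5,7-bis(methoxymethoxy)-2,2-dimethyl-6-(3-methylbut-2-en-1-yl)chroman-8-yl]-2-{8-(methoxymethoxy)-2,2-dimethyl-5-[(triisopropylsilyl)oxy]-2H-chromen-6-yl}ethan-1-one | O=C(Cc1cc(OCOC)c2OC(C)(C)C=Cc2c1O[Si](C(C)C)(C(C)C)C(C)C)c1c(OCOC)c(CC=C(C)C)c(OCOC)c2c1OC(C)(C)CC2 | intermediate
24 | 1-[7-hydroxy-5-(methoxymethoxy)-2,2-dimethyl-6-(3-methylbut-2-en-1-yl)chroman-8-yl]-2-{8-(methoxymethoxy)-2,2-dimethyl-5-[(triisopropylsilyl)oxy]-2H-chromen-6-yl}ethan-1-one | O=C(Cc1cc(OCOC)c2OC(C)(C)C=Cc2c1O[Si](C(C)C)(C(C)C)C(C)C)c1c(O)c(CC=C(C)C)c(OCOC)c2c1OC(C)(C)CC2 | intermediate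
25 | 10-hydroxy-9-{8-(methoxymethoxy)-2,2-dimethyl-5-[(triisopropylsilyl)oxy]-2H-chromen-6-yl}-5-(methoxymethoxy)-2,2-dimethyl-6-(3-methylbut-2-en-1-yl)-3,4-dihydro-2H,8H-pyrano[2,3-f]chromene-8-thione (formed as its potassium thiolate) | S=c1c(-c3cc(OCOC)c4OC(C)(C)C=Cc4c3O[Si](C(C)C)(C(C)C)C(C)C)c(O)c2c(o1)c(CC=C(C)C)c(OCOC)c1c2OC(C)(C)CC1 | intermediate
26 | 9-{8-(methoxymethoxy)-2,2-dimethyl-5-[(triisopropylsilyl)oxy]-2H-chromen-6-yl}-5-(methoxymethoxy)-2,2-dimethyl-8-(methylsulfanyl)-6-(3-methylbut-2-en-1-yl)-3,4-dihydro-2H,10H-pyrano[2,3-f]chromen-10-one | CSc1c(-c3cc(OCOC)c4OC(C)(C)C=Cc4c3O[Si](C(C)C)(C(C)C)C(C)C)c(=O)c2c(o1)c(CC=C(C)C)c(OCOC)c1c2OC(C)(C)CC1 | intermediate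
27 | 9-[5-hydroxy-8-(methoxymethoxy)-2,2-dimethyl-2H-chromen-6-yl]-5-(methoxymethoxy)-2,2-dimethyl-8-(methylsulfanyl)-6-(3-methylbut-2-en-1-yl)-3,4-dihydro-2H,10H-pyrano[2,3-f]chromen-10-one (formed as its phenoxide) | CSc1c(-c3cc(OCOC)c4OC(C)(C)C=Cc4c3O)c(=O)c2c(o1)c(CC=C(C)C)c(OCOC)c1c2OC(C)(C)CC1 | intermediate
28 | bis(methoxymethyl) ether of the target (7-OH of ring A and 5'-OH of ring B each carry CH2OCH3) | CC(C)=CCc1c(OCOC)c2c(c3c(=O)c4c(oc13)oc1c3c(c(OCOC)cc14)OC(C)(C)C=C3)OC(C)(C)CC2 | intermediate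
29 | CNP0081330.0 | CC(C)=CCc1c(O)c2c(c3c(=O)c4c(oc13)oc1c3c(c(O)cc14)OC(C)(C)C=C3)OC(C)(C)CC2 | target

**Step count and risks**

Total step count: 18. Longest linear sequence: 12 steps (steps 1–7 and 14–18); the ring B branch is steps 8–13.

Steps most likely to fail:

Step 4. What may go wrong: metathesis on the doubly ortho-substituted styrene may be so slow that, at the temperature then needed, both tertiary allyl ethers rearrange (double Claisen) or cross-metathesis oligomers form before the ring closes. The fallback separates the two roles of the arms in time while forming the same bond. It sets out from 2. Palladium-catalysed O-alkylation with one equivalent of the tertiary allylic carbonate should give 2-hydroxy-4-(methoxymethoxy)-6-[(2-methylbut-3-en-2-yl)oxy]benzaldehyde F1. Wittig methylenation with excess Ph3P=CH2 should give 2-ethenyl-5-(methoxymethoxy)-3-[(2-methylbut-3-en-2-yl)oxy]phenol F2. Ring-closing metathesis of this less hindered diene (second-generation Grubbs catalyst, CH2Cl2, 40 °C) should give 7-(methoxymethoxy)-2,2-dimethyl-2H-chromen-5-ol F3. A second palladium-catalysed O-alkylation of F3 gives 5, where the route is rejoined; heating 5 to 120 °C gives 7.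

Step 14. What may go wrong: slow oxidative addition of zerovalent palladium to the electron-rich aryl bromide flanked by the silyloxy group, or aldol self-condensation and double arylation of the ketone enolate. The fallback makes the C3–C1' bond by Suzuki–Miyaura coupling after ring C is built. It sets out from 11 and 22.
- Chelation-controlled MOM cleavage of 11 (MgBr2·OEt2) should give 1-[7-hydroxy-5-(methoxymethoxy)-2,2-dimethyl-6-(3-methylbut-2-en-1-yl)chroman-8-yl]ethan-1-one F4.
- CS2/KOt-Bu should close ring C to the 4-hydroxy-2H-chromene-2-thione F5, which is S-methylated in the same flask (MeI) to the 2-(methylsulfanyl)chromone F6.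
- Iodination at C3 (NIS, MeCN, 0 °C) should give the 3-iodo-2-(methylsulfanyl)chromone F7.
- Miyaura borylation of 22 (B2pin2, PdCl2(dppf), KOAc, dioxane, 85 °C) should give the pinacol boronate F8.
- Coupling of F7 with F8 (Pd(OAc)2, SPhos, K3PO4, toluene–water, 80 °C) comes back to the route at 26.

Step 7. What may go wrong: lateral deprotonation at the benzylic/allylic CH2 of the prenyl group or at the chromane C4H2, both flanked by MOM ethers, competing with ring lithiation. The fallback uses electrophilic ortho-formylation of a phenol and no organolithium. It sets out from 8.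
- MOM removal (HCl, MeOH, rt) should give 2,2-dimethyl-6-(3-methylbut-2-en-1-yl)chromane-5,7-diol F9.
- Magnesium-mediated ortho-formylation (MgCl2, Et3N, paraformaldehyde, MeCN, reflux) at the only free ring carbon should give 5,7-dihydroxy-2,2-dimethyl-6-(3-methylbut-2-en-1-yl)chromane-8-carbaldehyde F10.
- Double MOM protection (NaH, MOMCl, DMF) should give 5,7-bis(methoxymethoxy)-2,2-dimethyl-6-(3-methylbut-2-en-1-yl)chromane-8-carbaldehyde F11.
- Addition of MeMgBr should give racemic 1-[5,7-bis(methoxymethoxy)-2,2-dimethyl-6-(3-methylbut-2-en-1-yl)chroman-8-yl]ethan-1-ol F12.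
- Dess–Martin oxidation comes back to the route at 11.

**Further compounds**

F1 | step 4 | 2-hydroxy-4-(methoxymethoxy)-6-[(2-methylbut-3-en-2-yl)oxy]benzaldehyde | O=Cc1c(O)cc(OCOC)cc1OC(C)(C)C=C
F2 | step 4 | 2-ethenyl-5-(methoxymethoxy)-3-[(2-methylbut-3-en-2-yl)oxy]phenol | C=Cc1c(O)cc(OCOC)cc1OC(C)(C)C=C
F3 | step 4 | 7-(methoxymethoxy)-2,2-dimethyl-2H-chromen-5-ol | CC1(C)C=Cc2c(O)cc(OCOC)cc2O1
F4 | step 14 | 1-[7-hydroxy-5-(methoxymethoxy)-2,2-dimethyl-6-(3-methylbut-2-en-1-yl)chroman-8-yl]ethan-1-one | CC(=O)c1c(O)c(CC=C(C)C)c(OCOC)c2c1OC(C)(C)CC2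
F5 | step 14 | 10-hydroxy-5-(methoxymethoxy)-2,2-dimethyl-6-(3-methylbut-2-en-1-yl)-3,4-dihydro-2H,8H-pyrano[2,3-f]chromene-8-thione | S=c1cc(O)c2c(o1)c(CC=C(C)C)c(OCOC)c1c2OC(C)(C)CC1
F6 | step 14 | 5-(methoxymethoxy)-2,2-dimethyl-8-(methylsulfanyl)-6-(3-methylbut-2-en-1-yl)-3,4-dihydro-2H,10H-pyrano[2,3-f]chromen-10-one | CSc1cc(=O)c2c(o1)c(CC=C(C)C)c(OCOC)c1c2OC(C)(C)CC1
F7 | step 14 | 9-iodo-5-(methoxymethoxy)-2,2-dimethyl-8-(methylsulfanyl)-6-(3-methylbut-2-en-1-yl)-3,4-dihydro-2H,10H-pyrano[2,3-f]chromen-10-one | CSc1c(I)c(=O)c2c(o1)c(CC=C(C)C)c(OCOC)c1c2OC(C)(C)CC1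
F8 | step 14 | {[8-(methoxymethoxy)-2,2-dimethyl-6-(4,4,5,5-tetramethyl-1,3,2-dioxaborolan-2-yl)-2H-chromen-5-yl]oxy}tri(propan-2-yl)silane | CC1(C)C=Cc2c(O1)c(OCOC)cc(B3OC(C)(C)C(C)(C)O3)c2O[Si](C(C)C)(C(C)C)C(C)C
F9 | step 7 | 2,2-dimethyl-6-(3-methylbut-2-en-1-yl)chromane-5,7-diol | CC1(C)CCc2c(O)c(CC=C(C)C)c(O)cc2O1
F10 | step 7 | 5,7-dihydroxy-2,2-dimethyl-6-(3-methylbut-2-en-1-yl)chromane-8-carbaldehyde | O=Cc1c(O)c(CC=C(C)C)c(O)c2c1OC(C)(C)CC2
F11 | step 7 | 5,7-bis(methoxymethoxy)-2,2-dimethyl-6-(3-methylbut-2-en-1-yl)chromane-8-carbaldehyde | O=Cc1c(OCOC)c(CC=C(C)C)c(OCOC)c2c1OC(C)(C)CC2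
F12 | step 7 | 1-[5,7-bis(methoxymethoxy)-2,2-dimethyl-6-(3-methylbut-2-en-1-yl)chroman-8-yl]ethan-1-ol (racemic) | CC(O)c1c(OCOC)c(CC=C(C)C)c(OCOC)c2c1OC(C)(C)CC2
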